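16.5 % is the number I carry. It is the branch share: over-reacted product divided by the sum of over-reacted product and over-reaction product, pooled over the last readings of the gamma and delta runs. In the usual term, it is a selectivity.

| flask | substrate | gas phase | remark | time |
|---|---|---|---|---|
| gamma | 0.75 M | 200 mM (held) | run made earlier |  |
| delta | 1.1 M | 200 mM (held) | run made earlier |  |
| teal | 1.5 M | 200 mM (held) |  | 1.5 h |
| blue | 1.5 M | 200 mM (held) |  | 3.0 h |
| amber | 1.5 M | 200 mM (held) |  | 6.0 h |

| run | time / min | over-reacted product / % | substrate / % | over-reaction product / % | target / % |
|---|---|---|---|---|---|
| gamma | 15.0 | 0.4 | 86.7 | 2.1 | 11.4 |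
| gamma | 40.0 | 1.4 | 61.9 | 13.5 | 21.4 |
| gamma | 80.0 | 6.5 | 33.9 | 37.2 | 19.6 |
| gamma | 120 | 11.7 | 17.7 | 58.4 | 12.4 |
| delta | 8.00 | 0.5 | 95.2 | 0 | 5.8 |
| delta | 20.0 | 1.0 | 82.5 | 3.7 | 13.6 |
| delta | 50.0 | 3.2 | 58.1 | 15.4 | 22.2 |
| delta | 120 | 9.8 | 24.9 | 50.4 | 14.9 |

(standard deviation of a reading: 0.5 percentage points)

- which of these there is most of at the end, counted by the substrate in it, teal (over-reacted product / target / substrate / over-reaction product)
- which of these there is most of at the end, counted by the substrate in it, blue (over-reacted product / target / substrate / over-reaction product)
- which of these there is most of at the end, counted by the substrate in it, amber (over-reacted product / target / substrate / over-reaction product)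
- how much there is at the end of the one of these that leads, in percent of the substrate charged: teal
- how much there is at the end of the one of these that leads, in percent of the substrate charged: blue
- how much there is at the end of the one of these that leads, in percent of the substrate charged: amber

The charge sits in four forms, so I reckon the remainder of substrate and target, and the share splits the rest.

First, the clock. I read the substrate's decay as 0.0162 min⁻¹ late in gamma and 0.0121 min⁻¹ late in delta. Times charge, these are 0.0122 M min⁻¹ and 0.0133 M min⁻¹, so I scale the rate inversely with charge. At the charge of teal, blue and amber that gives 0.00888 min⁻¹, and I estimate that teal keeps 45.0 % of its substrate.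

That remainder is 0.675 M, less than delta's charge, so from there I run at delta's rate. By this estimate blue keeps 15.1 % and amber 1.71 %.

Next, the target. Gamma's last readings put it at 0.701 of the substrate. In my estimate for teal, both products together then come to 23.5 % and the target to 31.5 %, each less than the substrate, so substrate leads teal at about 45.0 %.

The share then gives over-reaction product of 62.0 % in blue and 81.1 % in amber, and there it leads.

The weak link is the split itself. If over-reaction product fed over-reacted product, the share would climb with time. So I test it inside delta. Over-reaction product goes from 15.4 % to 50.4 % between 50.0 min and 120 min, while the share reads 17.2 % and then 16.3 %. With a scatter of 0.5 percentage points on each reading, the share read in delta does not climb. So I read two parallel branches from the target.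

The forecast reads “substrate goes to target, then over-reaction product, then over-reacted product”. It names substrate at 43 % for teal, over-reaction product at 56 % for blue and over-reacted product at 63 % for amber. We part on amber's leader.

The flasks give substrate at 43.4 % in teal, over-reaction product at 64.0 % in blue and over-reaction product at 83.0 % in amber.

    substrate + dissolved gas → target (k = 0.00200 M⁻¹ s⁻¹)
    gas phase ⇌ dissolved gas, rate k2*(csat - [dissolved gas]) (kL = 0.00220 s⁻¹)
    dissolved gas + target → over-reacted product (k = 7.70 × 10⁻⁴ M⁻¹ s⁻¹)
    dissolved gas + target → over-reaction product (k = 0.00390 M⁻¹ s⁻¹)

Left for 60.0 h, amber holds over-reaction product at 83.5 %. The share on amber's remainder of substrate 0.320 % and target 0.239 % gives 83.0 %. Blue read at 5.0 h holds substrate 1.29 % and target 0.965 %, so the share gives 81.6 %, and its over-reaction product stands at 81.6 %.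

(All runs are simulated from invented constants, noise included.)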